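**Retrosynthetic overview**

1. (S)-Hopeafuran ⇐ catalytic enantioselective protonation of the per-silylated enol of racemic hopeafuran; the Cα–H stereocentre (α to the ketone, doubly benzylic, base-labile) is made last.
2. Seven-membered ring (C=O, C4, C3a, C3, C1′, C6′, Cα) ⇐ six-membered spiro ring (C=O, C4, C3a, C3, C6′, Cα) of a cyclohexadienone, by a dienone–phenol 1,2-shift of C3 from C6′ to C1′; the spirodienone ⇐ an acyclic phenol by oxidative dearomatization with a trivalent iodine reagent in the same flask, with no prefunctionalization at C3, C6′ or C1′.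
3. Enabling feature: in resorcinol ring A the carbon C6′ that bears Cα is para to O-3′ and ortho to O-5′, so a free 3′-OH makes C6′ the ipso electrophile; C3 (enol-ether carbon of the furan ring) is peri to the C4 acyl arm and reaches C6′ through a six-membered ring; the shift then leaves C3 on C1′, meta to both oxygens, where no direct coupling could place it.
4. Acyclic phenol ⇐ Pd α-arylation of a deoxybenzoin with silyl-protected 4-bromo-3-methoxyphenol; deoxybenzoin ⇐ Claisen condensation/decarboxylation of a benzofuran-4-carboxylate with (4-methoxyphenyl)acetic acid; benzofuran ⇐ iodination and Sonogashira/heteroannulation of methyl 3,5-dihydroxybenzoate with 4-ethynylanisole.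
5. Order of ring formation: furan ring (step 2), then the six-membered spiro ring and its enlargement to the seven-membered ring (both in step 8).

Key step: step 8

Remark: the stereocentre is read as (S) (CIP order C=O > C6′ > 4-hydroxyphenyl > H); locants used: benzofuran O1, C2, C3, C3a, C4 to C7, C7a; Cα = the methine carbon; ring A = resorcinol ring, C1′ (bonded to C3) to C6′ (bonded to Cα), oxygens on C3′ and C5′.

**Route**

Step 1
Reactants: 1 methyl 3,5-dihydroxybenzoate
Product: 2 methyl 3,5-dihydroxy-2-iodobenzoate
Conditions: N-iodosuccinimide (1.0 equiv), MeCN, −20 °C to 0 °C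
Reagents that add atoms: N-iodosuccinimide, O=C1CCC(=O)N1I
Why: Electrophilic aromatic iodination at C2, which is ortho to one hydroxyl and para to the other (the kinetically preferred site of resorcinols toward N-halosuccinimides, present twice by symmetry), whereas C4 between the hydroxyls is favoured only under iodine/bicarbonate conditions; one equivalent at low temperature should limit di-iodination.

Step 2
Reactants: 2 methyl 3,5-dihydroxy-2-iodobenzoate; 3 4-ethynylanisole
Product: 5 methyl 6-hydroxy-2-(4-methoxyphenyl)-1-benzofuran-4-carboxylate, via alkynylphenol 4 (not isolated)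
Conditions: PdCl2(PPh3)2 (3 mol %), CuI (5 mol %), Et3N, DMF, 60 °C
Reagents that add atoms: none
Why: Sonogashira coupling followed in the same flask by 5-endo-dig heteroannulation of the ortho-phenoxide onto the metal-activated alkyne (benzofuran synthesis from ortho-iodophenols); the second hydroxyl is meta to the alkyne and cannot cyclize, and the phenoxide should outcompete the ester carbonyl.

Step 3
Reactants: 5 methyl 6-hydroxy-2-(4-methoxyphenyl)-1-benzofuran-4-carboxylate
Product: 6 methyl 6-methoxy-2-(4-methoxyphenyl)-1-benzofuran-4-carboxylate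
Conditions: MeI, K2CO3, acetone, 56 °C
Reagents that add atoms: iodomethane, CI
Why: Williamson ether synthesis on the only phenol; the methyl ether is inert to every later step up to BBr3.

Step 4
Reactants: 6 methyl 6-methoxy-2-(4-methoxyphenyl)-1-benzofuran-4-carboxylate; 7 (4-methoxyphenyl)acetic acid
Product: 9 1-[6-methoxy-2-(4-methoxyphenyl)-1-benzofuran-4-yl]-2-(4-methoxyphenyl)ethan-1-one, via β-keto acid 8 (not isolated)
Conditions: LiN(SiMe3)2 (3.5 equiv), THF, −10 °C to 23 °C; then aq. HCl, 50 °C
Reagents that add atoms: none
Why: Crossed Claisen condensation of the arylacetic acid dianion (enediolate) with the non-enolizable methyl ester gives a β-keto carboxylate that cannot accept a second nucleophile and loses CO2 on acidification (decarboxylative Claisen condensation, a one-flask ester-to-benzyl-ketone conversion).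

Step 5
Reactants: 10 4-bromo-3-methoxyphenol
Product: 11 (4-bromo-3-methoxyphenoxy)tri(propan-2-yl)silane
Conditions: i-Pr3SiCl, imidazole, DMF, 23 °C
Reagents that add atoms: chlorotri(propan-2-yl)silane, CC(C)[Si](Cl)(C(C)C)C(C)C
Why: Standard silylation of the phenol; the bulky silyl ether should survive phosphate base at 100 °C and is cleaved later by fluoride.

Step 6
Reactants: 9 1-[6-methoxy-2-(4-methoxyphenyl)-1-benzofuran-4-yl]-2-(4-methoxyphenyl)ethan-1-one; 11 (4-bromo-3-methoxyphenoxy)tri(propan-2-yl)silane
Product: 12 (±)-1-[6-methoxy-2-(4-methoxyphenyl)-1-benzofuran-4-yl]-2-(4-methoxyphenyl)-2-{2-methoxy-4-[tri(propan-2-yl)silyloxy]phenyl}ethan-1-one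
Conditions: Pd2(dba)3 (2 mol %), XPhos (8 mol %), K3PO4, toluene, 100 °C
Reagents that add atoms: none
Why: Palladium-catalysed α-arylation of a ketone, in which K3PO4 deprotonates the acidic deoxybenzoin, the bulky biarylphosphine supports oxidative addition of the electron-rich ortho-methoxy bromide to zerovalent palladium and reductive elimination to the crowded triarylmethine, and a second arylation at the tertiary carbon is sterically excluded; the new centre is formed as the racemate on purpose.

Step 7
Reactants: 12 (±)-silyl ether from step 6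
Product: 13 (±)-2-(4-hydroxy-2-methoxyphenyl)-1-[6-methoxy-2-(4-methoxyphenyl)-1-benzofuran-4-yl]-2-(4-methoxyphenyl)ethan-1-one
Conditions: HF·pyridine, THF, 0 °C to 23 °C
Reagents that add atoms: none
Why: Fluoride cleavage of the aryl silyl ether (Si–F bond formation) under acidic conditions frees the one phenol needed for oxidation while the four methyl ethers stay.

Step 8
Reactants: 13 (±)-2-(4-hydroxy-2-methoxyphenyl)-1-[6-methoxy-2-(4-methoxyphenyl)-1-benzofuran-4-yl]-2-(4-methoxyphenyl)ethan-1-one
Product: 15 (±)-hopeafuran tetramethyl ether with free 3′-OH (OMe at benzofuran C6, at C5′ of ring A and at C4 of both aryl groups), via spirodienone 14 (not isolated)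
Conditions: PhI(OCOCF3)2 (1.05 equiv), (CF3)2CHOH–CH2Cl2 (1:1), −20 °C to 0 °C; then CF3SO3H (20 mol %), 0 °C to 23 °C
Reagents that add atoms: none
Why: PhI(OCOCF3)2 binds the only free phenol (O-3′) and, as PhI leaves, the phenoxonium ion is attacked at its para carbon C6′ (ipso to Cα) by C3 of the benzofuran, the enol-ether β-carbon, in a 6-exo-trig spirocyclization that gives dienone 14; CF3SO3H then protonates the dienone oxygen and C3 shifts from C6′ to C1′ through a three-membered bridged cation (dienone–phenol rearrangement), which enlarges the six-membered spiro ring to the seven-membered ring and ends with loss of H+ from C1′ and rearomatization. The closest known reaction types are the trivalent-iodine para-spirocyclization of phenols by tethered electron-rich arenes and the acid-induced dienone–phenol ring enlargement of spirodienones, as in the proaporphine to aporphine and homoproaporphine to homoaporphine conversions; relief of crowding at the quaternary spiro carbon and aromatization drive the shift. No stereocentre is set: the spiro carbon of 14 is stereogenic only until it becomes an arene carbon again, both diastereomers of 14 converge on 15, and Cα stays racemic. Site selectivity of the first bond: the phenol is the only ring that can exchange onto iodine, C6′ is the only cationic carbon the tether can reach, and C3 should win over C5 of the benzofuran (which would give a five-membered spiro-indanone) because C5 is ortho to the deactivating acyl group and a five-membered closure would hold the cation near the plane of the arene. Selectivity of the shift: C3 migrates in preference to Cα because its bridged cation is a 2-aryl oxocarbenium ion stabilized by O1 and the 4-methoxyphenyl group whereas Cα is an electron-poor α-keto carbon, and the shift ends at C1′ and not at the methoxy-bearing C5′ because only at C1′ can a proton be lost, a shift to C5′ being reversible. Loss of the Cα proton to a quinone methide is held back by the ortho-methoxy group, which keeps the Cα–H bond in the plane of the ring (allylic 1,3-strain), by the base-free acidic medium, and by adding the strong acid only after the oxidant is consumed, which also protects the product phenol from over-oxidation.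

Step 9
Reactants: 15 (±)-hopeafuran tetramethyl ether with free 3′-OH
Product: 16 (±)-hopeafuran
Conditions: BBr3 (10 equiv), CH2Cl2, −78 °C to 23 °C; then H2O
Reagents that add atoms: none
Why: BBr3 cleavage of aryl methyl ethers (Lewis acid–base adduct, then attack of bromide on methyl) is standard for polymethylated stilbenoid benzofurans; the material is racemic, so any enolization of the ketone under these conditions costs nothing.

Step 10
Reactants: 16 (±)-hopeafuran
Product: 17 hopeafuran hexakis(trimethylsilyl) derivative (five aryl silyl ethers and the silyl enol ether C(OSiMe3)=Cα)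
Conditions: Me3SiOTf (7 equiv), Et3N (9 equiv), CH2Cl2, 0 °C to 23 °C; pentane extraction, no chromatography
Reagents that add atoms: trimethylsilyl trifluoromethanesulfonate, C[Si](C)(C)OS(=O)(=O)C(F)(F)F
Why: Soft enolization and O-silylation with Me3SiOTf/Et3N turn the five phenols into aryl silyl ethers and the acidic α,α-diaryl ketone into its silyl enol ether, which erases the stereocentre (stereoablation) and gives one achiral substrate for the last step.

Step 11
Reactants: 17 hopeafuran hexakis(trimethylsilyl) derivative
Product: 19 (S)-hopeafuran, via pentakis(trimethylsilyl) ether 18 (not isolated)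
Conditions: 3,3′-bis(2,4,6-triisopropylphenyl)-1,1′-binaphthyl-2,2′-diyl N-triflylthiophosphoramide (10 mol %, the enantiomer that delivers the (S)-ketone), PhOH (1.1 equiv), toluene, 23 °C; then MeOH, citric acid (cat.), 0 °C
Reagents that add atoms: none
Why: Catalytic enantioselective protonation of a silyl enol ether by a chiral Brønsted acid with phenol as the stoichiometric achiral proton source, a reaction type established for silyl enol ethers of 2-aryl cycloalkanones including seven-membered ones: the chiral anion holds the silyloxocarbenium ion pair so that the proton goes to the Re face of Cα (C(OSi) > C6′ > aryl), which sets (S) (the sense of induction is to be established in a pilot run), and the aryl O–SiMe3 groups are then methanolysed under weakly acidic conditions that do not enolize the ketone.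

**Compound list**

1 | methyl 3,5-dihydroxybenzoate | COC(=O)c1cc(O)cc(O)c1 | starting material
2 | methyl 3,5-dihydroxy-2-iodobenzoate | COC(=O)c1cc(O)cc(O)c1I | intermediate
3 | 4-ethynylanisole (1-ethynyl-4-methoxybenzene) | C#Cc1ccc(OC)cc1 | starting material
4 | methyl 3,5-dihydroxy-2-[(4-methoxyphenyl)ethynyl]benzoate | COC(=O)c1cc(O)cc(O)c1C#Cc1ccc(OC)cc1 | intermediate
5 | methyl 6-hydroxy-2-(4-methoxyphenyl)-1-benzofuran-4-carboxylate | COC(=O)c1cc(O)cc2oc(-c3ccc(OC)cc3)cc12 | intermediate
6 | methyl 6-methoxy-2-(4-methoxyphenyl)-1-benzofuran-4-carboxylate | COC(=O)c1cc(OC)cc2oc(-c3ccc(OC)cc3)cc12 | intermediate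
7 | (4-methoxyphenyl)acetic acid | COc1ccc(CC(=O)O)cc1 | starting material
8 | (±)-3-[6-methoxy-2-(4-methoxyphenyl)-1-benzofuran-4-yl]-2-(4-methoxyphenyl)-3-oxopropanoic acid | COc1ccc(cc1)C(C(=O)O)C(=O)c1cc(OC)cc2oc(-c3ccc(OC)cc3)cc12 | intermediate
9 | 1-[6-methoxy-2-(4-methoxyphenyl)-1-benzofuran-4-yl]-2-(4-methoxyphenyl)ethan-1-one | COc1ccc(CC(=O)c2cc(OC)cc3oc(-c4ccc(OC)cc4)cc23)cc1 | intermediate
10 | 4-bromo-3-methoxyphenol | COc1cc(O)ccc1Br | starting material
11 | (4-bromo-3-methoxyphenoxy)tri(propan-2-yl)silane | COc1cc(O[Si](C(C)C)(C(C)C)C(C)C)ccc1Br | intermediate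
12 | (±)-1-[6-methoxy-2-(4-methoxyphenyl)-1-benzofuran-4-yl]-2-(4-methoxyphenyl)-2-{2-methoxy-4-[tri(propan-2-yl)silyloxy]phenyl}ethan-1-one | COc1ccc(cc1)C(c1ccc(O[Si](C(C)C)(C(C)C)C(C)C)cc1OC)C(=O)c1cc(OC)cc2oc(-c3ccc(OC)cc3)cc12 | intermediate
13 | (±)-2-(4-hydroxy-2-methoxyphenyl)-1-[6-methoxy-2-(4-methoxyphenyl)-1-benzofuran-4-yl]-2-(4-methoxyphenyl)ethan-1-one | COc1ccc(cc1)C(c1ccc(O)cc1OC)C(=O)c1cc(OC)cc2oc(-c3ccc(OC)cc3)cc12 | intermediate
14 | spirodienone: 2-methoxycyclohexa-2,5-dien-4-one whose C1 (future C6′) is the spiro atom of the six-membered ring C3–C3a–C4–C(=O)–Cα(H)(4-methoxyphenyl); racemic mixture of diastereomers | O=C1C=CC2(C(OC)=C1)C(c1ccc(OC)cc1)C(=O)c1cc(OC)cc3oc(-c4ccc(OC)cc4)c2c13 | intermediate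
15 | (±)-hopeafuran tetramethyl ether with free 3′-OH (OMe at benzofuran C6, at C5′ and at C4 of both aryl groups) | O=C1c2cc(OC)cc3oc(-c4ccc(OC)cc4)c(c23)-c2cc(O)cc(OC)c2C1c1ccc(OC)cc1 | intermediate
16 | (±)-hopeafuran | O=C1c2cc(O)cc3oc(-c4ccc(O)cc4)c(c23)-c2cc(O)cc(O)c2C1c1ccc(O)cc1 | intermediate
17 | hopeafuran hexakis(trimethylsilyl) derivative (silyl enol ether, five aryl silyl ethers) | C[Si](C)(C)OC1=C(c2ccc(O[Si](C)(C)C)cc2)c2c(O[Si](C)(C)C)cc(O[Si](C)(C)C)cc2-c2c(-c3ccc(O[Si](C)(C)C)cc3)oc3cc(O[Si](C)(C)C)cc1c23 | intermediate
18 | (S)-hopeafuran pentakis(trimethylsilyl) ether | O=C1c2cc(O[Si](C)(C)C)cc3oc(-c4ccc(O[Si](C)(C)C)cc4)c(c23)-c2cc(O[Si](C)(C)C)cc(O[Si](C)(C)C)c2[C@@H]1c1ccc(O[Si](C)(C)C)cc1 | intermediate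
19 | (S)-hopeafuran | O=C1c2cc(O)cc3oc(-c4ccc(O)cc4)c(c23)-c2cc(O)cc(O)c2[C@@H]1c1ccc(O)cc1 | target

**Step count and risks**

Total step count: 11. Longest linear sequence: 10 steps (steps 1–4 and 6–11, from methyl 3,5-dihydroxybenzoate); step 5 is a one-step side branch.

Steps most likely to fail:

Step 8. The oxidized phenol may shed the Cα proton (quinone-methide formation), or the oxidant may attack the electron-rich 2-arylbenzofuran, before C3 reaches C6′. The fallback removes the acidic proton before the oxidation by carrying Cα as an enol derivative. It sets out from 12: KN(SiMe3)2 and allyl chloroformate (THF, −78 °C) should O-acylate the crowded enolate to the allyl enol carbonate F1 (E/Z mixture). HF·pyridine then frees the phenol to give enol carbonate phenol F2. PhI(OCOCF3)2 in (CF3)2CHOH followed by CF3SO3H should lead through the spirodienone enol carbonate F3 to the seven-membered allyl enol carbonate F4. Both alkene isomers are expected to react, because the oxidized 4-hydroxystyrene unit is a vinylogous quinone-methide cation in which the former C=C bond can rotate. Pd(PPh3)4 (a zerovalent palladium complex) with HCO2H/Et3N in THF then effects decarboxylative protonation of the allyl enol carbonate, and the route is rejoined at racemic ketone 15.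

Step 11. Facial discrimination in the proton transfer may be poor, since all four substituents of the enol C=C are aryl or siloxy, and the acid catalyst may partly racemize the product. The fallback replaces asymmetric catalysis by separation plus recycling. It sets out from 16, which is separated by preparative chromatography on a polysaccharide chiral stationary phase with an acidic eluent (supercritical CO2/MeOH, 0.1% HCO2H) into 19 and its mirror image (R)-hopeafuran F5. F5 is re-racemized with catalytic Et3N in MeOH (the acidity that makes the centre labile is used here) and returned to the separation. The route is rejoined at 19.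

Step 10. O-Silylation of the hindered ketone may stay incomplete, and aryl O–SiMe3 groups of 17, which cannot be chromatographed, may hydrolyse before step 11. The fallback is a two-tier silyl scheme with isolable intermediates. It sets out from 16: t-BuMe2SiCl/imidazole (DMF) should give the chromatographable pentakis(tert-butyldimethylsilyl) ether F6. KN(SiMe3)2 then Me3SiCl (THF, −78 °C) gives the trimethylsilyl enol ether F7. The chiral acid/PhOH protonation of step 11 gives the (S)-ketone pentakis(tert-butyldimethylsilyl) ether F8. HF·pyridine buffered with pyridine (THF, 0 °C) removes the aryl silyl groups without base, and the route is rejoined at 19.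

**Further compounds**

F1 | step 8 | allyl enol carbonate of 12 (E/Z mixture) | C=CCOC(=O)OC(=C(c1ccc(OC)cc1)c1ccc(O[Si](C(C)C)(C(C)C)C(C)C)cc1OC)c1cc(OC)cc2oc(-c3ccc(OC)cc3)cc12
F2 | step 8 | enol carbonate phenol (E/Z mixture) | C=CCOC(=O)OC(=C(c1ccc(OC)cc1)c1ccc(O)cc1OC)c1cc(OC)cc2oc(-c3ccc(OC)cc3)cc12
F3 | step 8 | spirodienone enol carbonate (racemic, not isolated) | O=C1C=CC2(C(OC)=C1)C(c1ccc(OC)cc1)=C(OC(=O)OCC=C)c1cc(OC)cc3oc(-c4ccc(OC)cc4)c2c13
F4 | step 8 | seven-membered allyl enol carbonate with free 3′-OH | C=CCOC(=O)OC1=C(c2ccc(OC)cc2)c2c(OC)cc(O)cc2-c2c(-c3ccc(OC)cc3)oc3cc(OC)cc1c23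
F5 | step 11 | (R)-hopeafuran | O=C1c2cc(O)cc3oc(-c4ccc(O)cc4)c(c23)-c2cc(O)cc(O)c2[C@H]1c1ccc(O)cc1
F6 | step 10 | (±)-hopeafuran pentakis(tert-butyldimethylsilyl) ether | O=C1c2cc(O[Si](C)(C)C(C)(C)C)cc3oc(-c4ccc(O[Si](C)(C)C(C)(C)C)cc4)c(c23)-c2cc(O[Si](C)(C)C(C)(C)C)cc(O[Si](C)(C)C(C)(C)C)c2C1c1ccc(O[Si](C)(C)C(C)(C)C)cc1
F7 | step 10 | trimethylsilyl enol ether of F6 | C[Si](C)(C)OC1=C(c2ccc(O[Si](C)(C)C(C)(C)C)cc2)c2c(O[Si](C)(C)C(C)(C)C)cc(O[Si](C)(C)C(C)(C)C)cc2-c2c(-c3ccc(O[Si](C)(C)C(C)(C)C)cc3)oc3cc(O[Si](C)(C)C(C)(C)C)cc1c23
F8 | step 10 | (S)-hopeafuran pentakis(tert-butyldimethylsilyl) ether | O=C1c2cc(O[Si](C)(C)C(C)(C)C)cc3oc(-c4ccc(O[Si](C)(C)C(C)(C)C)cc4)c(c23)-c2cc(O[Si](C)(C)C(C)(C)C)cc(O[Si](C)(C)C(C)(C)C)c2[C@@H]1c1ccc(O[Si](C)(C)C(C)(C)C)cc1
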